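**Retrosynthetic overview**
- The two outer CH2 bridges are cut first (ortho-quinone methide coupling). This gives the bis-Mannich base of methylenebis(2,4,6-trihydroxypropiophenone) (rings B and B′, from the bought aromatic ketone) and two molecules of propionylfilicinic acid (rings A and A′).
- Ring A is cut at two bonds: from the ring carbonyl carbon C1 (next to CMe2) to the acyl-bearing C2, and from the enol carbon C3 to the ring CH C4. This gives 3-ethoxy-4,4-dimethylcyclobutenone and an ethoxyalkyne that carries the propionyl group as a silyl-protected carbinol.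
- Enabling feature: C6 of each end ring is quaternary (two methyl groups) and sits between the C1 ketone and the C5 enol carbon, so the ring cannot aromatize. It is a 6,6-dimethylcyclohexa-2,4-dien-1-one, the 6π-electrocyclization product of a dienylketene with an isopropylidene terminus. The oxygens at C1, C3 and C5 map onto a ketene carbonyl, an ynol ether and a cyclobutenone enol ether.
- Ring order: the four-membered ring (dimethylketene plus ethoxyacetylene), then ring A by ring expansion of it, then the B–CH2–B′ core, then attachment of two copies of ring A in the last step.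

Key step: step 3

Remark: the target has no stereocenter and is handled as the enol tautomer drawn. The carbinol center carried by the alkyne fragment is racemic and is erased by the later oxidation.

**Step 1**
Reactants: 1 isobutyryl chloride; 2 ethoxyacetylene
Product: 4 3-ethoxy-4,4-dimethylcyclobut-2-en-1-one, via dimethylketene 3 (not isolated)
Conditions: Et3N, MeCN, 0 → 40 °C
Reagents that add atoms: none
Why: Dehydrochlorination should give dimethylketene, which should add the electron-rich alkyne in a regioselective thermal [2+2] cycloaddition (ketene carbonyl carbon to the unsubstituted alkyne carbon), the standard ketene–alkoxyacetylene route to 3-alkoxycyclobutenones; no stereocenter is formed.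

**Step 2**
Reactants: 2 ethoxyacetylene; 5 propanal
Product: 8 rac-tert-butyl[(1-ethoxypent-1-yn-3-yl)oxy]dimethylsilane, via lithium ethoxyacetylide 6 (not isolated), via lithium 1-ethoxypent-1-yn-3-olate 7 (not isolated)
Conditions: n-BuLi, THF, −78 °C; EtCHO, −78 → 0 °C; then TBSCl, imidazole, DMF, 25 °C
Reagents that add atoms: tert-butyldimethylsilyl chloride (TBSCl), CC(C)(C)[Si](C)(C)Cl
Why: Acetylide 1,2-addition to the aldehyde followed by in situ O-silylation of the alkoxide should avoid isolation of the acid-labile propargylic alcohol; the carbinol center is racemic and is removed in step 5.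

**Step 3**
Reactants: 4 3-ethoxy-4,4-dimethylcyclobut-2-en-1-one; 8 rac-tert-butyl[(1-ethoxypent-1-yn-3-yl)oxy]dimethylsilane
Product: 12 rac-2-[1-(tert-butyldimethylsilyloxy)propyl]-3,5-diethoxy-6,6-dimethylcyclohexa-2,4-dien-1-one, via vinylketene 9 (not isolated), via cyclobutenone adduct 10 (not isolated), via dienylketene 11 (not isolated)
Conditions: 8 (1.5 equiv), hν (300 nm), toluene, 25 °C; then 80 °C, dark
Reagents that add atoms: none
Why: Proposed new method: irradiation should open 4 by 4π-electrocyclic cleavage to vinylketene 9, whose ketene C=C should add ynol ether 8 in a [2+2] cycloaddition; this closes the four-membered ring of 10 and makes both the bond from the ring carbonyl carbon to the carbon carrying the masked acyl group and the bond from the ethoxy-bearing alkyne carbon to the ring CH. Warming should open 10 by a second 4π-electrocyclic cleavage to dienylketene 11, which should close the six-membered ring by thermal disrotatory 6π-electrocyclization onto its isopropylidene terminus. The closest known reaction type is the Danheiser benzannulation of cyclobutenones with alkoxy- and silyloxyalkynes, together with the known thermal closure of dienylketenes to 6,6-disubstituted cyclohexa-2,4-dienones; what is new is that the 4,4-dimethyl group leaves a quaternary carbon, so the cascade should stop at the non-aromatizable dienone and not at a phenol. No ring stereocenter is created, since the sp3 carbon of 10 is transient and the side-chain carbinol center is racemic and later oxidized. The step needs regioselectivity in the cycloaddition, which the polarization of the ynol ether secures (its carbon β to oxygen attacks the electrophilic ketene carbon). It also needs the cycloaddition to outrun a [1,5]-hydrogen shift of 9, which generation of 9 at 25 °C in excess 8 should secure, while the reversible opening of 10 should funnel either alkene geometry to the cis-dienylketene that cyclizes.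

**Step 4**
Reactants: 12 rac-2-[1-(tert-butyldimethylsilyloxy)propyl]-3,5-diethoxy-6,6-dimethylcyclohexa-2,4-dien-1-one
Product: 13 rac-3,5-diethoxy-2-(1-hydroxypropyl)-6,6-dimethylcyclohexa-2,4-dien-1-one
Conditions: TBAF, AcOH, THF, 0 → 25 °C
Reagents that add atoms: none
Why: Buffered fluoride cleavage of the silyl ether should leave the two vinylogous-ester enol ethers and the dienone untouched.

**Step 5**
Reactants: 13 rac-3,5-diethoxy-2-(1-hydroxypropyl)-6,6-dimethylcyclohexa-2,4-dien-1-one
Product: 14 3,5-diethoxy-6,6-dimethyl-2-propanoylcyclohexa-2,4-dien-1-one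
Conditions: Dess–Martin periodinane, pyridine, CH2Cl2, 0 → 25 °C
Reagents that add atoms: none
Why: Dess–Martin oxidation of the secondary allylic alcohol under buffered, non-acidic conditions should give the ketone and removes the only stereocenter.

**Step 6**
Reactants: 14 3,5-diethoxy-6,6-dimethyl-2-propanoylcyclohexa-2,4-dien-1-one
Product: 15 3,5-dihydroxy-6,6-dimethyl-2-propanoylcyclohexa-2,4-dien-1-one (propionylfilicinic acid)
Conditions: 2 M aq HCl, THF, 50 °C
Reagents that add atoms: water, O
Why: Acid hydrolysis of the two vinylogous-ester enol ethers (addition of water, loss of ethanol) should unveil the enolized triketone, which the gem-dimethyl carbon keeps from aromatizing.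

**Step 7**
Reactants: 16 2,4,6-trihydroxypropiophenone (2 equiv enter the product); 17 formaldehyde
Product: 18 1,1'-[methylenebis(2,4,6-trihydroxy-3,1-phenylene)]bis(propan-1-one)
Conditions: 16 (3 equiv, excess recovered), 37% aq CH2O (1 equiv), K2CO3 (cat.), EtOH–H2O, 25 °C
Reagents that add atoms: none
Why: Phenol–formaldehyde condensation should join two molecules of 16 through the carbon of one molecule of formaldehyde with loss of water (hydroxymethylation of one ring at one of its two equivalent free positions, then attack of a second ring on the derived ortho-quinone methide), with the excess of 16 holding back higher oligomers.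

**Step 8**
Reactants: 18 1,1'-[methylenebis(2,4,6-trihydroxy-3,1-phenylene)]bis(propan-1-one)
Product: 19 1,1'-{methylenebis[5-[(dimethylamino)methyl]-2,4,6-trihydroxy-3,1-phenylene]}bis(propan-1-one)
Conditions: Me2N=CH2+ I− (2.2 equiv), i-Pr2NEt, MeCN, 0 → 25 °C
Reagents that add atoms: Eschenmoser's salt (N,N-dimethylmethyleneiminium iodide), C=[N+](C)C.[I-]
Why: Mannich aminomethylation (electrophilic aromatic substitution) should occur once on each phloroglucinol ring at its single free position, taking up two equivalents of the iminium salt, so over-reaction is not possible.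

**Step 9**
Reactants: 19 1,1'-{methylenebis[5-[(dimethylamino)methyl]-2,4,6-trihydroxy-3,1-phenylene]}bis(propan-1-one); 15 3,5-dihydroxy-6,6-dimethyl-2-propanoylcyclohexa-2,4-dien-1-one (2 equiv enter the product)
Product: 20 4,4'-{methylenebis[(2,4,6-trihydroxy-5-propanoyl-3,1-phenylene)methylene]}bis(3,5-dihydroxy-6,6-dimethyl-2-propanoylcyclohexa-2,4-dien-1-one) (target CNP0541376.0)
Conditions: 15 (2.2 equiv), 1,4-dioxane, 90 °C, N2 sweep
Reagents that add atoms: none
Why: Heating the phenolic Mannich base should expel dimethylamine from each ring to give ortho-quinone methides, each of which should be trapped by Michael addition of the C4 enol carbon of one molecule of the acidic 15, the only carbon nucleophile present because 19 has no free ring position (ortho-quinone methide generation from a phenolic Mannich base and addition of a cyclic 1,3-dicarbonyl).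

**Compound list**
1 | isobutyryl chloride | CC(C)C(=O)Cl | starting material
2 | ethoxyacetylene | CCOC#C | starting material
3 | dimethylketene | CC(C)=C=O | intermediate
4 | 3-ethoxy-4,4-dimethylcyclobut-2-en-1-one | CCOC1=CC(=O)C1(C)C | intermediate
5 | propanal | CCC=O | starting material
6 | lithium ethoxyacetylide | [Li]C#COCC | intermediate
7 | lithium 1-ethoxypent-1-yn-3-olate (racemic) | CCOC#CC(CC)O[Li] | intermediate
8 | rac-tert-butyl[(1-ethoxypent-1-yn-3-yl)oxy]dimethylsilane | CCOC#CC(CC)O[Si](C)(C)C(C)(C)C | intermediate
9 | 3-ethoxy-4-methylpenta-1,3-dien-1-one (vinylketene) | CCOC(C=C=O)=C(C)C | intermediate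
10 | 2-[1-(tert-butyldimethylsilyloxy)propyl]-3-ethoxy-4-(1-ethoxy-2-methylprop-1-en-1-yl)cyclobut-2-en-1-one (racemic, mixture of diastereomers) | CCOC1=C(C(CC)O[Si](C)(C)C(C)(C)C)C(=O)C1C(OCC)=C(C)C | intermediate
11 | (3E)-2-[1-(tert-butyldimethylsilyloxy)propyl]-3,5-diethoxy-6-methylhepta-1,3,5-trien-1-one (dienylketene, racemic; ketene-bearing carbon and isopropylidene-bearing carbon cis) | O=C=C(C(CC)O[Si](C)(C)C(C)(C)C)/C(OCC)=C\C(OCC)=C(C)C | intermediate
12 | rac-2-[1-(tert-butyldimethylsilyloxy)propyl]-3,5-diethoxy-6,6-dimethylcyclohexa-2,4-dien-1-one | CCOC1=CC(OCC)=C(C(CC)O[Si](C)(C)C(C)(C)C)C(=O)C1(C)C | intermediate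
13 | rac-3,5-diethoxy-2-(1-hydroxypropyl)-6,6-dimethylcyclohexa-2,4-dien-1-one | CCOC1=CC(OCC)=C(C(O)CC)C(=O)C1(C)C | intermediate
14 | 3,5-diethoxy-6,6-dimethyl-2-propanoylcyclohexa-2,4-dien-1-one | CCOC1=CC(OCC)=C(C(=O)CC)C(=O)C1(C)C | intermediate
15 | 3,5-dihydroxy-6,6-dimethyl-2-propanoylcyclohexa-2,4-dien-1-one (propionylfilicinic acid) | CCC(=O)C1=C(O)C=C(O)C(C)(C)C1=O | intermediate
16 | 2,4,6-trihydroxypropiophenone | CCC(=O)c1c(O)cc(O)cc1O | starting material
17 | formaldehyde | C=O | starting material
18 | 1,1'-[methylenebis(2,4,6-trihydroxy-3,1-phenylene)]bis(propan-1-one) | CCC(=O)c1c(O)cc(O)c(Cc2c(O)cc(O)c(C(=O)CC)c2O)c1O | intermediate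
19 | 1,1'-{methylenebis[5-[(dimethylamino)methyl]-2,4,6-trihydroxy-3,1-phenylene]}bis(propan-1-one) | CCC(=O)c1c(O)c(CN(C)C)c(O)c(Cc2c(O)c(CN(C)C)c(O)c(C(=O)CC)c2O)c1O | intermediate
20 | 4,4'-{methylenebis[(2,4,6-trihydroxy-5-propanoyl-3,1-phenylene)methylene]}bis(3,5-dihydroxy-6,6-dimethyl-2-propanoylcyclohexa-2,4-dien-1-one) | CCC(=O)C1=C(O)C(Cc2c(O)c(Cc3c(O)c(CC4=C(O)C(C)(C)C(=O)C(C(=O)CC)=C4O)c(O)c(C(=O)CC)c3O)c(O)c(C(=O)CC)c2O)=C(O)C(C)(C)C1=O | target

**Step count**
Total steps: 9. Longest linear sequence: 6 steps (steps 1, 3, 4, 5, 6, 9).

**Steps most likely to fail**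

1. Step 3. The vinylketene may isomerize by [1,5]-hydrogen shift from a terminal methyl group or dimerize faster than the ynol ether intercepts it, or the photochemical opening of the alkoxycyclobutenone may be inefficient. The fallback uses known chemistry; it sets out from 16 and comes back at 15. Dearomatizing gem-dimethylation of 2,4,6-trihydroxypropiophenone 16 with MeI (2 equiv) and NaOMe in MeOH should give propionylfilicinic acid 15 directly, so that the six steps leading to 15 are not needed. The fallback makes no new compound and is entered below as F0.

2. Step 9. The methylene bridges may exchange by retro-Friedel–Crafts cleavage and recombination (rottlerone-type scrambling) at 90 °C, or the second coupling may stall. The fallback changes the order of bridge formation; it sets out from 15 and comes back at 20. Aminomethylation of 15 with Eschenmoser's salt and i-Pr2NEt in MeCN should give 4-[(dimethylamino)methyl]-3,5-dihydroxy-6,6-dimethyl-2-propanoylcyclohexa-2,4-dien-1-one F1. Heating F1 with excess 16 in 1,4-dioxane should give the mixed dimer 3,5-dihydroxy-6,6-dimethyl-2-propanoyl-4-(2,4,6-trihydroxy-3-propanoylbenzyl)cyclohexa-2,4-dien-1-one F2, which has a single free aromatic position. Condensation of two molecules of F2 with one molecule of formaldehyde 17 (37% aq CH2O, K2CO3 (cat.), EtOH–H2O, 25 °C) should close the central bridge and give 20.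

3. Step 5. The electron-rich allylic carbinol may ionize and lose water (or be trapped at the derived cation) before it is oxidized. The fallback introduces the acyl group after ring construction, so no carbinol is made; it sets out from 4 and comes back at 15. Irradiation of 4 with ethoxyacetylene 2 (300 nm, toluene, 25 °C) and then warming to 80 °C should give, by the same ring expansion, 3,5-diethoxy-6,6-dimethylcyclohexa-2,4-dien-1-one F3. Hydrolysis of F3 with 2 M aq HCl in THF should give filicinic acid F4. C-acylation of F4 with propionic anhydride and boron trifluoride diethyl etherate (Friedel–Crafts-type acylation; the two free ring carbons are equivalent) should give 15.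

**Further compounds**
F0 | step 3 | none | none
F1 | step 9 | 4-[(dimethylamino)methyl]-3,5-dihydroxy-6,6-dimethyl-2-propanoylcyclohexa-2,4-dien-1-one | CCC(=O)C1=C(O)C(CN(C)C)=C(O)C(C)(C)C1=O
F2 | step 9 | 3,5-dihydroxy-6,6-dimethyl-2-propanoyl-4-(2,4,6-trihydroxy-3-propanoylbenzyl)cyclohexa-2,4-dien-1-one | CCC(=O)C1=C(O)C(Cc2c(O)cc(O)c(C(=O)CC)c2O)=C(O)C(C)(C)C1=O
F3 | step 5 | 3,5-diethoxy-6,6-dimethylcyclohexa-2,4-dien-1-one | CCOC1=CC(OCC)=CC(=O)C1(C)C
F4 | step 5 | filicinic acid (3,5-dihydroxy-6,6-dimethylcyclohexa-2,4-dien-1-one) | CC1(C)C(=O)C=C(O)C=C1O
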